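## Retrosynthetic overview

- The ArA–CH2–ArB bond is cut reductively: the bridging CH2 is one of the two equivalent formyl carbons of jensenone (the symmetric diformyl isovaleryl phloroglucinol). No formaldehyde or Mannich/benzyl electrophile is used, and the formyl group that does not react is the aldehyde of the target.
- The nucleophile is the single free ring C–H of the ring-A monomer, 1-(4,6-dihydroxy-2-methoxy-3-methylphenyl)-2-methylpropan-1-one.
- Jensenone comes from phloroglucinol by C-isovalerylation, then double formylation.
- The ring-A monomer comes from 2-methylphloroglucinol by C-isobutyrylation, chelation-controlled bis-MOM protection, O-methylation of the one remaining OH, and MOM removal.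
- No ring is formed: both benzene rings are purchased. Order of assembly: ring-A monomer (4 steps), ring-B dialdehyde (2 steps), reductive union (1 step).

Assumption: the target SMILES has no stereocentres (the molecule is achiral), so "single enantiomer" imposes no stereochemical requirement.

## Route

**Step 1**
Reactants: 1 (2-methylbenzene-1,3,5-triol, 2-methylphloroglucinol); 2 (2-methylpropanoyl chloride)
Product: 3, 1-(2,4,6-trihydroxy-3-methylphenyl)-2-methylpropan-1-one
Conditions: 2 (1.05 equiv), AlCl3 (3.5 equiv), PhNO2, rt to 60 °C; aq HCl
Reagents that add atoms: 2-methylpropanoyl chloride (2), CC(C)C(Cl)=O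
Why: Friedel–Crafts C-acylation; the two open ring positions of 1 are equivalent and the first acyl group deactivates the ring, so a single mono-ketone forms.

**Step 2**
Reactants: 3; 4 (chloromethyl methyl ether, MOMCl)
Product: 5, 1-[2-hydroxy-4,6-bis(methoxymethoxy)-3-methylphenyl]-2-methylpropan-1-one
Conditions: MOMCl (2.1 equiv), i-Pr2NEt (2.6 equiv), CH2Cl2, 0 °C to rt
Reagents that add atoms: chloromethyl methyl ether (4), COCCl
Why: Chelation-controlled selective O-alkylation (MOM ether formation); the non-chelated 4-OH and the less hindered 6-OH react, while the 2-OH wedged between the C-methyl and the C=O keeps its buttressed hydrogen bond, as expected from partial alkylation of C-methyl phloroacylphenones, so the oxygen left free is the one that must become OMe.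

**Step 3**
Reactants: 5; 6 (iodomethane)
Product: 7, 1-[2-methoxy-4,6-bis(methoxymethoxy)-3-methylphenyl]-2-methylpropan-1-one
Conditions: MeI (3 equiv), K2CO3, DMF, 50 °C
Reagents that add atoms: iodomethane (6), CI
Why: Williamson ether synthesis on the only remaining OH; carbonate in DMF breaks the chelate without enolising the ketone, and MOM ethers are base-stable.

**Step 4**
Reactants: 7
Product: 8, 1-(4,6-dihydroxy-2-methoxy-3-methylphenyl)-2-methylpropan-1-one
Conditions: 3 M HCl, MeOH, 50 °C, dilute
Reagents that add atoms: none
Why: Acid-catalysed acetal (MOM) solvolysis; methanol traps the released formaldehyde as dimethoxymethane so the nucleophilic C5–H is not hydroxymethylated, and the aryl methyl ether and ketone are inert.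

**Step 5**
Reactants: 9 (benzene-1,3,5-triol, phloroglucinol); 10 (3-methylbutanoyl chloride)
Product: 11, 1-(2,4,6-trihydroxyphenyl)-3-methylbutan-1-one
Conditions: 10 (1.0 equiv), AlCl3 (3.5 equiv), CH2Cl2–MeNO2, 0 to 40 °C; aq HCl
Reagents that add atoms: 3-methylbutanoyl chloride (10), CC(C)CC(Cl)=O
Why: Friedel–Crafts C-acylation; all three ring positions are equivalent and mono-acylation deactivates the ring.

**Step 6**
Reactants: 11; 12 (dichloromethyl methyl ether)
Product: 13, jensenone, 2,4,6-trihydroxy-5-(3-methylbutanoyl)benzene-1,3-dicarbaldehyde
Conditions: Cl2CHOMe (3 equiv), TiCl4 (6 equiv), CH2Cl2, –10 °C to rt; 1 M HCl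
Reagents that add atoms: dichloromethyl methyl ether (12), COC(Cl)Cl (formyl carbon; formyl oxygen from the reagent or from water on hydrolysis); water, O
Why: Double Rieche formylation; both remaining ring carbons are ortho/para to three titanium phenoxides, and the chelated ketone is inert.

**Step 7 (key step)**
Reactants: 8; 13 (2.5 equiv, excess recovered); 14 (Hantzsch ester, diethyl 2,6-dimethyl-1,4-dihydropyridine-3,5-dicarboxylate, hydride donor)
Product: 15, Robustaol A
Conditions: 13 (2.5 equiv), 14 (1.5 equiv), L-proline (20 mol%), EtOH–CH2Cl2, 40 °C, slow addition of 8
Reagents that add atoms: none (the bridging carbon is a formyl carbon of 13; 14 supplies only hydrogen)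
Why: Proposed new method: a desymmetrising reductive Friedel–Crafts (Knoevenagel/Betti-type) arylation in which proline activates one of the two equivalent formyl groups of 13 as an iminium, the only free ring carbon in either partner (C5 of 8) adds, loss of proline/water gives an ortho-quinone methide, and the Hantzsch ester reduces it by conjugate hydride transfer with re-aromatisation; this should outrun addition of a second, doubly ortho-substituted aryl, and the Hantzsch ester does not reduce the chelated ketones or the remaining aldehyde, which sits on a more electron-rich ring and is therefore less reactive. The closest known reaction types are the organocatalytic three-component reductive alkylation of cyclic 1,3-dicarbonyls and hydroxycoumarins with aryl aldehydes and Hantzsch ester, acid-catalysed Hantzsch-ester reduction of in-situ ortho-quinone methides, and the hydride reduction of acylphloroglucinols to alkylphloroglucinols via ortho-quinone methides. The expected by-products are grandinol (over-reduction of the excess 13) and the 2:1 adduct.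

Atom balance for step 7: C12H16O4 (8) + C13H14O6 (13) + 2 H → C25H30O9 (15) + H2O.

## Compound list

1 | 2-methylbenzene-1,3,5-triol (2-methylphloroglucinol) | Cc1c(O)cc(O)cc1O | starting material
2 | 2-methylpropanoyl chloride | CC(C)C(Cl)=O | starting material (reagent)
3 | 1-(2,4,6-trihydroxy-3-methylphenyl)-2-methylpropan-1-one | CC(C)C(=O)c1c(O)cc(O)c(C)c1O | intermediate
4 | chloromethyl methyl ether | COCCl | starting material (reagent)
5 | 1-[2-hydroxy-4,6-bis(methoxymethoxy)-3-methylphenyl]-2-methylpropan-1-one | CC(C)C(=O)c1c(OCOC)cc(OCOC)c(C)c1O | intermediate
6 | iodomethane | CI | starting material (reagent)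
7 | 1-[2-methoxy-4,6-bis(methoxymethoxy)-3-methylphenyl]-2-methylpropan-1-one | CC(C)C(=O)c1c(OCOC)cc(OCOC)c(C)c1OC | intermediate
8 | 1-(4,6-dihydroxy-2-methoxy-3-methylphenyl)-2-methylpropan-1-one | CC(C)C(=O)c1c(O)cc(O)c(C)c1OC | intermediate
9 | benzene-1,3,5-triol (phloroglucinol) | Oc1cc(O)cc(O)c1 | starting material
10 | 3-methylbutanoyl chloride | CC(C)CC(Cl)=O | starting material (reagent)
11 | 1-(2,4,6-trihydroxyphenyl)-3-methylbutan-1-one | CC(C)CC(=O)c1c(O)cc(O)cc1O | intermediate
12 | dichloromethyl methyl ether | COC(Cl)Cl | starting material (reagent)
13 | jensenone, 2,4,6-trihydroxy-5-(3-methylbutanoyl)benzene-1,3-dicarbaldehyde | CC(C)CC(=O)c1c(O)c(C=O)c(O)c(C=O)c1O | intermediate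
14 | Hantzsch ester, diethyl 2,6-dimethyl-1,4-dihydropyridine-3,5-dicarboxylate | CCOC(=O)C1=C(C)NC(C)=C(C1)C(=O)OCC | starting material (reagent, H donor)
15 | Robustaol A | COc1c(C)c(O)c(Cc2c(O)c(C=O)c(O)c(C(=O)CC(C)C)c2O)c(O)c1C(=O)C(C)C | target

## Step count and risks

Total steps: 7. Longest linear sequence: 5 (steps 1–4, then 7); steps 5–6 form the convergent branch.

Steps most likely to fail, each with a fallback that changes the approach:

1. **Step 7, reductive desymmetrising arylation.** Risks are low electrophilicity of the chelated aldehyde, over-reduction to grandinol, and 2:1 adduct formation. Fallback: abandon the aldehyde-as-linker idea and use the classical ortho-quinone-methide coupling. Mono-formylate 11 (1 equiv Rieche) to 2,4,6-trihydroxy-3-(3-methylbutanoyl)benzaldehyde, convert 8 to its C5 Mannich base (CH2O/Me2NH), and heat the two together so the quinone methide from 8 is trapped by the free ring carbon of the mono-aldehyde.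

2. **Step 2, regioselective bis-MOM protection.** The risk is a 2-OH/6-OH isomer mixture. Fallback: build the ring-A monomer by silicon-blocked iterative directed ortho-metalation. Start from 1-methoxy-3,5-bis(methoxymethoxy)benzene (from 5-methoxyresorcinol). Lithiate between the two OMOM groups and quench with TMSCl to block that position; lithiate and quench with MeI; lithiate and quench with the isobutyryl Weinreb amide. HCl/MeOH then removes both MOM groups and the TMS group to give 8 with unambiguous regiochemistry.

3. **Step 6, double formylation.** The risk is stalling at the mono-aldehyde or titanium-mediated side reactions at the ketone. Fallback: reverse the bond order. Vilsmeier–Haack diformylation of phloroglucinol (POCl3/DMF) gives 2,4-diformylphloroglucinol, then Lewis-acid Friedel–Crafts isovalerylation (10, TiCl4 or AlCl3) at the one remaining ring position gives 13.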